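The route rests on annulating ring B onto a ring-A ketone (labdane numbering). In one pot the enol of 2,2,6-trimethylcyclohexanone attacks an ynone through C10 at the alkyne carbon C9 (Michael) and the ynone methyl carbon C6 then condenses with the ring-A carbonyl C5 (aldol), so that the C9–C10 and C5–C6 bonds, ring B and the quaternary C10 centre arise together. The step exploits the C7 oxygen of ring B, 1,3 to both C5 and C9, and the quaternary C4 that leaves C10 as the only enolizable position. The precursor is just the commercial ketone and 6,6-diethoxyhex-3-yn-2-one; the C11 peroxide is introduced last.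

Key step: step 2

Remarks
- Numbering: labdane numbering throughout. Ring A = C1–C5, C10 (C4 gem-dimethyl, C10 methyl); ring B = C5–C10; C17 = exocyclic methylene on C8; side chain C11–C16 on C9 (C15 = hemiacetal carbon, C16 = formyl carbon). β = the face of the C10 methyl group.
- Assumption: the (R)-phosphoric acid is taken to deliver the (4aR)-dienone 6; if the sense of induction is opposite, the (S)-acid is used with no other change.
- Assumption: C15 of the peroxyhemiacetal is a labile anomeric centre and is taken to settle in the (15R) configuration of the target.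
- Compounds 1, 2, 4, 14 and 15 are commercial.

Step 1
Reactants: 1 4,4-diethoxybut-1-yne; 2 N-methoxy-N-methylacetamide
Product: 3 6,6-diethoxyhex-3-yn-2-one
Conditions: n-BuLi, THF, −78 °C; then 2, −78 → 0 °C; aq. NH4Cl
Reagents that add atoms: none
Why: The lithium acetylide adds once to the N-methoxy-N-methylamide and the chelated tetrahedral intermediate collapses to the ynone only on work-up (Weinreb ketone synthesis); no stereocentre is formed.

Step 2
Reactants: 4 2,2,6-trimethylcyclohexan-1-one (racemic); 3 6,6-diethoxyhex-3-yn-2-one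
Product: 6 (4aR)-4-(2,2-diethoxyethyl)-4a,8,8-trimethyl-5,6,7,8-tetrahydronaphthalen-2(4aH)-one, via enedione 5 (not isolated)
Conditions: (R)-3,3'-bis(2,4,6-triisopropylphenyl)-1,1'-binaphthyl-2,2'-diyl hydrogen phosphate (10 mol %), cyclohexane, 60 °C; then NaOEt (30 mol %), EtOH, 70 °C, same flask
Reagents that add atoms: none
Why: Proposed new method: the chiral phosphoric acid converts 4 into its only possible enol (C4 is quaternary) and, hydrogen-bonded to the enol hydroxyl and to the ynone carbonyl, directs C10 onto the alkyne carbon C9 of 3; the allenol tautomerizes to enedione 5, and NaOEt then equilibrates the C8=C9 geometry, forms the C6 methyl-ketone enolate and drives its aldol condensation with the ring-A carbonyl C5. The closest known reaction types are the phosphoric-acid-catalysed (enol) Michael addition of α-branched cyclic ketones to enones and the Robinson-type annulation of ketones with alkynones to cyclohexa-2,5-dienones. Ring B closes in a 6-(enolendo)-exo-trig aldol addition followed by E1cB dehydration. The only stereocentre, the quaternary C10, is set in the Michael step by the catalyst-controlled face of the enol and cannot epimerize; both enantiomers of 4 converge through the achiral enol. The step needs C–C bond formation at C10 by 1,4-addition, secured by the single enolizable position and by the unhindered sp carbon of the ynone, and an aldol between C6 and C5 only, secured because C5 has no α-hydrogen after the Michael step and only the C6 enolate can reach it through a six-membered transition state. Loss of ethoxide from C12 through the C11 dienolate is reversible in ethanolic NaOEt, whereas dehydration to the cross-conjugated dienone is not.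

Step 3
Reactants: 6 (4aR)-4-(2,2-diethoxyethyl)-4a,8,8-trimethyl-5,6,7,8-tetrahydronaphthalen-2(4aH)-one
Product: 8 12,12-diethoxy-13,14,15,16,17-pentanorlabdan-7β-ol, via ketone 7 (not isolated)
Conditions: Li (excess), liquid NH3/THF, EtOH (excess), −78 → −33 °C; then NH4Cl
Reagents that add atoms: none
Why: Dissolving-metal (Birch-type) reduction takes each enone in turn through its radical anion, the β-carbons C9 and C5 being protonated axially, anti to the axial C10 methyl, which should set 9α-H (equatorial side chain) and 5α-H (trans ring fusion); the ketone 7 released by ethanol is reduced further to the equatorial 7β-alcohol, and the acetal is inert.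

Step 4
Reactants: 8 12,12-diethoxy-13,14,15,16,17-pentanorlabdan-7β-ol
Product: 7 12,12-diethoxy-13,14,15,16,17-pentanorlabdan-7-one
Conditions: Dess–Martin periodinane (1,1,1-triacetoxy-1,1-dihydro-1,2-benziodoxol-3(1H)-one), NaHCO3, CH2Cl2, 0 °C → rt
Reagents that add atoms: none
Why: Dess–Martin oxidation of the secondary alcohol returns the C7 ketone needed for α-functionalization without touching the acetal or the C5 and C9 centres, neither of which is α to the carbonyl.

Step 5
Reactants: 7 12,12-diethoxy-13,14,15,16,17-pentanorlabdan-7-one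
Product: 11 12,12-diethoxy-13,14,15,16-tetranorlabd-8(17)-en-7-one, via Mannich base 9 (not isolated), via methiodide 10 (not isolated)
Conditions: LiN(SiMe3)2, THF, −78 °C; (CH3)2N=CH2 I (Eschenmoser's salt), −78 → 0 °C; then MeI, CH2Cl2, rt; aq. NaHCO3
Reagents that add atoms: dimethylmethyleneammonium iodide (Eschenmoser's salt), C=[N+](C)C.[I-]
Why: Kinetic deprotonation should occur at C8, because the axial C6 hydrogen is screened by the syn-axial C10 methyl and the 4β-methyl (trans-fused 2-decalones enolize away from the ring fusion); Mannich reaction of the enolate, N-methylation and E1cB loss of trimethylamine (Eschenmoser methylenation) give the exocyclic enone, and the transient C8 centre disappears.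

Step 6
Reactants: 11 12,12-diethoxy-13,14,15,16-tetranorlabd-8(17)-en-7-one
Product: 12 12,12-diethoxy-13,14,15,16-tetranorlabd-8(17)-en-7β-ol
Conditions: NaBH4, CeCl3·7H2O, MeOH, −78 °C
Reagents that add atoms: none
Why: Luche reduction gives clean 1,2-addition to the enone, and axial hydride delivery on the α-face (flanked only by the axial 5α- and 9α-hydrogens) should give the equatorial 7β-allylic alcohol.

Step 7
Reactants: 12 12,12-diethoxy-13,14,15,16-tetranorlabd-8(17)-en-7β-ol
Product: 13 7β-hydroxy-13,14,15,16-tetranorlabd-8(17)-en-12-al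
Conditions: pyridinium p-toluenesulfonate (cat.), acetone/H2O (9:1), 40 °C
Reagents that add atoms: water, O
Why: Mild acid-catalysed hydrolysis of the diethyl acetal unmasks the C12 aldehyde; the pyridinium salt is too weak an acid to ionize the allylic alcohol or to move the exocyclic double bond.

Step 8
Reactants: 14 3-bromo-1,1-dimethoxypropane; 15 triphenylphosphine
Product: 16 (3,3-dimethoxypropyl)triphenylphosphonium bromide
Conditions: MeCN, reflux
Reagents that add atoms: none
Why: SN2 quaternization of the phosphine by the primary bromide gives the phosphonium salt; the acetal is untouched under neutral conditions.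

Step 9
Reactants: 16 (3,3-dimethoxypropyl)triphenylphosphonium bromide
Product: 18 4,4-dimethoxy-2-(triphenylphosphoranylidene)butanal, via ylide 17 (not isolated)
Conditions: n-BuLi, THF, −78 → 0 °C; then HCO2Et, 0 °C → rt
Reagents that add atoms: ethyl formate, CCOC=O
Why: Deprotonation gives the non-stabilized ylide 17, which is C-formylated by ethyl formate; the liberated ethoxide deprotonates the formylphosphonium ion to the stabilized α-formyl ylide (ylide acylation).

Step 10
Reactants: 13 7β-hydroxy-13,14,15,16-tetranorlabd-8(17)-en-12-al; 18 4,4-dimethoxy-2-(triphenylphosphoranylidene)butanal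
Product: 19 7β-hydroxy-15,15-dimethoxylabda-8(17),12E-dien-16-al
Conditions: toluene, 100 °C
Reagents that add atoms: none
Why: Wittig olefination with a stabilized α-substituted formyl ylide is reversible before oxaphosphetane collapse and should give the (E)-2-alkyl-2-enal (C11 trans to the formyl group); the free 7-hydroxyl and the acetal are inert.

Step 11
Reactants: 19 7β-hydroxy-15,15-dimethoxylabda-8(17),12E-dien-16-al
Product: 21 15,15-dimethoxy-7β-(triethylsilyloxy)labda-8(17),11E-dien-16-al (C13 epimers), via silyl dienol ether 20 (not isolated)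
Conditions: Et3SiOSO2CF3 (2.5 equiv), Et3N, CH2Cl2, −78 → −30 °C; then Bu4NF/AcOH (1:2), THF, −78 °C
Reagents that add atoms: triethylsilyl trifluoromethanesulfonate, CC[Si](CC)(CC)OS(=O)(=O)C(F)(F)F
Why: Soft enolization (O-silylation of the enal, then removal of the γ-hydrogen at C11 by Et3N) gives the 1-silyloxy-1,3-diene 20 and silylates O7; buffered fluoride at −78 °C cleaves only the enol silyl ether and the dienolate is protonated kinetically at the α-carbon C13 (deconjugative protonation), so the (11E)-β,γ-unsaturated aldehyde should result, its C13 centre being removed in the next step.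

Step 12
Reactants: 21 15,15-dimethoxy-7β-(triethylsilyloxy)labda-8(17),11E-dien-16-al
Product: 22 (11S)-11-hydroperoxy-15,15-dimethoxy-7β-(triethylsilyloxy)labda-8(17),12E-dien-16-al
Conditions: O2 (1 atm), di-tert-butyl hyponitrite (3 mol %), PhCF3, 30 °C, dark
Reagents that add atoms: dioxygen, O=O
Why: Radical-chain autoxidation of a β,γ-unsaturated carbonyl compound (the reaction type by which 3-alkenals give 4-hydroperoxy-2-alkenals): the doubly activated C13–H is abstracted, O2 adds at the C11 terminus of the delocalized radical so that the conjugated (12E)-enal is restored, and the peroxyl radical carries the chain; C11 should be attacked on the face away from the quaternary C10 in the rotamer that keeps H9 eclipsed with the π-system (allylic 1,3-strain), which corresponds to 11S.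

Step 13
Reactants: 22 (11S)-11-hydroperoxy-15,15-dimethoxy-7β-(triethylsilyloxy)labda-8(17),12E-dien-16-al
Product: 24 (11S,15R)-11,15-epidioxy-7β,15-dihydroxylabda-8(17),12-dien-16-al (CNP0269954.2), via hydroperoxy dial 23 (not isolated)
Conditions: AcOH/THF/H2O (3:1:1), 25 °C
Reagents that add atoms: water, O
Why: Aqueous acetic acid cleaves the triethylsilyl ether and hydrolyses the dimethyl acetal; the liberated C15 aldehyde is captured by the C11 hydroperoxide, which cannot reach the trans-disposed C16 formyl group, to close the seven-membered peroxyhemiacetal, the anomeric C15 centre equilibrates, and the acid is too weak for Hock cleavage of the hydroperoxide.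

Compound list
1 | 4,4-diethoxybut-1-yne | C#CCC(OCC)OCC | starting material
2 | N-methoxy-N-methylacetamide | CC(=O)N(C)OC | starting material
3 | 6,6-diethoxyhex-3-yn-2-one | CC(=O)C#CCC(OCC)OCC | intermediate
4 | 2,2,6-trimethylcyclohexan-1-one (racemic) | CC1CCCC(C)(C)C1=O | starting material
5 | (R)-2-(1,1-diethoxy-5-oxohex-3-en-3-yl)-2,6,6-trimethylcyclohexan-1-one (enedione, C8=C9 geometry not fixed) | CC(=O)C=C(CC(OCC)OCC)[C@@]1(C)CCCC(C)(C)C1=O | intermediate
6 | (4aR)-4-(2,2-diethoxyethyl)-4a,8,8-trimethyl-5,6,7,8-tetrahydronaphthalen-2(4aH)-one (ring-B cross-conjugated dienone) | O=C1C=C(CC(OCC)OCC)[C@@]2(C)CCCC(C)(C)C2=C1 | intermediate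
7 | 12,12-diethoxy-13,14,15,16,17-pentanorlabdan-7-one (5α-H, 9α-H, 10β-CH3) | C1[C@H](CC(OCC)OCC)[C@@]2(C)CCCC(C)(C)[C@@H]2CC1=O | intermediate
8 | 12,12-diethoxy-13,14,15,16,17-pentanorlabdan-7β-ol (5α-H, 9α-H, 10β-CH3) | C1[C@H](CC(OCC)OCC)[C@@]2(C)CCCC(C)(C)[C@@H]2C[C@@H]1O | intermediate
9 | 17-(dimethylamino)-12,12-diethoxy-13,14,15,16-tetranorlabdan-7-one (Mannich base, C8 epimers) | CN(C)CC1[C@H](CC(OCC)OCC)[C@@]2(C)CCCC(C)(C)[C@@H]2CC1=O | intermediate
10 | 12,12-diethoxy-7-oxo-13,14,15,16-tetranorlabdan-17-yl(trimethyl)ammonium iodide (methiodide of 9) | C[N+](C)(C)CC1[C@H](CC(OCC)OCC)[C@@]2(C)CCCC(C)(C)[C@@H]2CC1=O.[I-] | intermediate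
11 | 12,12-diethoxy-13,14,15,16-tetranorlabd-8(17)-en-7-one | C=C1[C@H](CC(OCC)OCC)[C@@]2(C)CCCC(C)(C)[C@@H]2CC1=O | intermediate
12 | 12,12-diethoxy-13,14,15,16-tetranorlabd-8(17)-en-7β-ol | C=C1[C@H](CC(OCC)OCC)[C@@]2(C)CCCC(C)(C)[C@@H]2C[C@@H]1O | intermediate
13 | 7β-hydroxy-13,14,15,16-tetranorlabd-8(17)-en-12-al | C=C1[C@H](CC=O)[C@@]2(C)CCCC(C)(C)[C@@H]2C[C@@H]1O | intermediate
14 | 3-bromo-1,1-dimethoxypropane | BrCCC(OC)OC | starting material
15 | triphenylphosphine | c1ccc(cc1)P(c1ccccc1)c1ccccc1 | starting material
16 | (3,3-dimethoxypropyl)triphenylphosphonium bromide | COC(CC[P+](c1ccccc1)(c1ccccc1)c1ccccc1)OC.[Br-] | intermediate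
17 | (3,3-dimethoxypropylidene)triphenylphosphorane | COC(CC=P(c1ccccc1)(c1ccccc1)c1ccccc1)OC | intermediate
18 | 4,4-dimethoxy-2-(triphenylphosphoranylidene)butanal | O=CC(CC(OC)OC)=P(c1ccccc1)(c1ccccc1)c1ccccc1 | intermediate
19 | 7β-hydroxy-15,15-dimethoxylabda-8(17),12E-dien-16-al | C=C1[C@H](C/C=C(/C=O)CC(OC)OC)[C@@]2(C)CCCC(C)(C)[C@@H]2C[C@@H]1O | intermediate
20 | 15,15-dimethoxy-7β,16-bis(triethylsilyloxy)labda-8(17),11E,13(16)E-triene | C=C1[C@H](/C=C/C(CC(OC)OC)=C/O[Si](CC)(CC)CC)[C@@]2(C)CCCC(C)(C)[C@@H]2C[C@@H]1O[Si](CC)(CC)CC | intermediate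
21 | 15,15-dimethoxy-7β-(triethylsilyloxy)labda-8(17),11E-dien-16-al (C13 epimers) | C=C1[C@H](/C=C/C(C=O)CC(OC)OC)[C@@]2(C)CCCC(C)(C)[C@@H]2C[C@@H]1O[Si](CC)(CC)CC | intermediate
22 | (11S)-11-hydroperoxy-15,15-dimethoxy-7β-(triethylsilyloxy)labda-8(17),12E-dien-16-al | C=C1[C@H]([C@@H](OO)/C=C(/C=O)CC(OC)OC)[C@@]2(C)CCCC(C)(C)[C@@H]2C[C@@H]1O[Si](CC)(CC)CC | intermediate
23 | (11S)-11-hydroperoxy-7β-hydroxylabda-8(17),12E-diene-15,16-dial | C=C1[C@H]([C@@H](OO)/C=C(/C=O)CC=O)[C@@]2(C)CCCC(C)(C)[C@@H]2C[C@@H]1O | intermediate
24 | (5S,7S,9R,10S,11S,15R)-11,15-epidioxy-7β,15-dihydroxylabda-8(17),12-dien-16-al (CNP0269954.2) | C=C1[C@H]([C@@H]3C=C(C=O)C[C@H](O)OO3)[C@@]2(C)CCCC(C)(C)[C@@H]2C[C@@H]1O | target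

Total step count: 13. Longest linear sequence: 11 steps (steps 1–7 and 10–13); steps 8 and 9 make the side-chain ylide.

Steps most likely to fail

Step 2 (proposed new method). The hindered enol may not engage the ynone under Brønsted-acid catalysis, or its two faces may be poorly discriminated, so that the dienone forms slowly or with low enantiomeric purity. Fallback, from 4 and 3: the potassium enolate of 4 (KOC(CH3)3, THF/(CH3)3COH, 0 °C) is added to 3 and the crude enedione is cyclized with NaOEt in EtOH to the racemic dienone rac-4-(2,2-diethoxyethyl)-4a,8,8-trimethyl-5,6,7,8-tetrahydronaphthalen-2(4aH)-one F1. This is resolved by preparative chromatography on a chiral stationary phase (cellulose tris(3,5-dimethylphenylcarbamate), supercritical CO2/MeOH). The antipode (4aS)-4-(2,2-diethoxyethyl)-4a,8,8-trimethyl-5,6,7,8-tetrahydronaphthalen-2(4aH)-one F2 is set aside, and the (4aR)-enantiomer is compound 6, where the route is rejoined.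

Step 12. Hydrogen abstraction may occur at the allylic C7–H or C9–H or at the formyl C–H instead of C13–H, and oxygen may add to both faces of C11 (poor site and facial selectivity of the radical chain). Fallback, from 20 (intercepted in step 11 before the fluoride treatment): N-bromosuccinimide in THF at −78 °C brominates the γ-terminus of the silyl dienol ether to give the γ-bromo enal (11ξ)-11-bromo-15,15-dimethoxy-7β-(triethylsilyloxy)labda-8(17),12E-dien-16-al F3. Silver-assisted perhydrolysis (anhydrous H2O2 in Et2O, AgOSO2CF3, −30 °C) then replaces bromide by the hydroperoxy group with retention of the (12E)-enal, and returns to 22. If both C11 epimers form, they are separated at this stage.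

Step 11. The silyl triflate may ionize the C15 dimethyl acetal (loss of methanol to an enol ether), or the dienolate may be protonated at C11 and return the conjugated enal (thermodynamic instead of kinetic protonation). Fallback, from 19: the alcohol is silylated (Et3SiCl, imidazole, CH2Cl2) to the silyl ether 15,15-dimethoxy-7β-(triethylsilyloxy)labda-8(17),12E-dien-16-al F4. Condensation with pyrrolidine (benzene, molecular sieves, rt) gives the dienamine 15,15-dimethoxy-16-(pyrrolidin-1-yl)-7β-(triethylsilyloxy)labda-8(17),11E,13(16)E-triene F5. Cold buffered hydrolysis (aq. AcOH/NaOAc, 0 °C) protonates the dienamine at C13 and liberates the deconjugated aldehyde 21, where the route is rejoined.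

Further compounds
F1 | step 2 | rac-4-(2,2-diethoxyethyl)-4a,8,8-trimethyl-5,6,7,8-tetrahydronaphthalen-2(4aH)-one | O=C1C=C(CC(OCC)OCC)C2(C)CCCC(C)(C)C2=C1
F2 | step 2 | (4aS)-4-(2,2-diethoxyethyl)-4a,8,8-trimethyl-5,6,7,8-tetrahydronaphthalen-2(4aH)-one | O=C1C=C(CC(OCC)OCC)[C@]2(C)CCCC(C)(C)C2=C1
F3 | step 12 | (11ξ)-11-bromo-15,15-dimethoxy-7β-(triethylsilyloxy)labda-8(17),12E-dien-16-al | C=C1[C@H](C(Br)/C=C(/C=O)CC(OC)OC)[C@@]2(C)CCCC(C)(C)[C@@H]2C[C@@H]1O[Si](CC)(CC)CC
F4 | step 11 | 15,15-dimethoxy-7β-(triethylsilyloxy)labda-8(17),12E-dien-16-al | C=C1[C@H](C/C=C(/C=O)CC(OC)OC)[C@@]2(C)CCCC(C)(C)[C@@H]2C[C@@H]1O[Si](CC)(CC)CC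
F5 | step 11 | 15,15-dimethoxy-16-(pyrrolidin-1-yl)-7β-(triethylsilyloxy)labda-8(17),11E,13(16)E-triene | C=C1[C@H](/C=C/C(CC(OC)OC)=C/N3CCCC3)[C@@]2(C)CCCC(C)(C)[C@@H]2C[C@@H]1O[Si](CC)(CC)CC
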